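**Assumption (remark on the chemistry):** stilbene 7 is carried as an E/Z mixture and carbinol 18 is a transient racemate; hydrogenation erases both, so neither is controlled.

## The problem

Pakyonol (19) is a macrocyclic bis(bibenzyl): four benzene rings in a 20-membered ring, joined by two diaryl ether oxygens (ring A to ring B, ring C to ring D) and two CH2–CH2 bridges (ring B to ring C, ring D to ring A). Rings B and C are spanned para and rings A and D meta, so the large ring holds two para-phenylene units and its closure must compete with oligomerisation. There is no stereocentre, so nothing has to be controlled stereochemically; the open questions are where the ring is closed and how the oxygen substituents are told apart. Ring A carries a methyl ether and ring C a free phenol, each ortho to a diaryl ether oxygen, and they must be differentiated from the start because late selective methylation or demethylation would not be reliable. The target itself is robust, but the intermediates needed for ring closure are not: a para-aryloxy benzylic halide solvolyses easily, an arylboronate can protodeboronate, and benzyl ethers are lost in the hydrogenation that turns a stilbene into a bibenzyl, so the order of events matters. The feature that opens the chosen closure is the B–C bridge ArCH2–CH2Ar: its carbon on ring C can be delivered as carbon monoxide between the benzylic carbon of ring B and the ring C carbon para to the diaryl ether oxygen, giving an aryl ketone that benzylic hydrogenolysis later returns to CH2.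

## Retrosynthesis

**19 to 16 (functional-group removal).** No skeletal bond is cut. The bridge CH2 on ring C is traced back to a carbonyl and the ring C phenol to its benzyl ether, giving the macrocyclic 1,2-diarylethanone 16. Benzyl is preferred to an acyl or silyl group because it survives base, hydride and palladium catalysis. The forward reaction must reduce an aryl ketone to methylene and cleave the benzyl ether in one acid-promoted hydrogenolysis, passing through phenolic ketone 17 and carbinol 18.

**16 to 14 and 15 (key disconnection).** Both bonds at the carbonyl carbon are cut: CH2–C(=O) on the ring B side and C(=O)–aryl on ring C. Cutting a diaryl ether instead would need an activating group on an arene that must later be removed. Closing the bridge as a stilbene would put a rigid unit into the ring being formed. The carbonylative cut needs only a benzylic bromide and an arylboronate on an otherwise inert chain, so 14 is fully acyclic and carbon monoxide (15) is the linchpin. The forward reaction must insert CO before boron-to-palladium transfer and must close a 20-membered ring in preference to coupling two chains.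

**14 to 13 to 12 (installing the two reactive ends).** The C–Br bond of 14 is traced to the benzylic alcohol 13, and the C–B bond of 13 to the aryl chloride 12. Boron goes in before bromine because a benzylic bromide would not survive a palladium-catalysed borylation, whereas a free benzylic alcohol does. Both steps are functional-group changes on one chain and ask only for chemoselectivity.

**12 to 11 to 8 and 10 (ester reduction; C–O–D ether).** The benzylic alcohol of 12 comes from the methyl ester 11. The ring C carbon–oxygen bond of the C–O–D ether is then cut to phenol 8 and aryl bromide 10. Nucleophilic aromatic substitution would need a para formyl or nitro group on ring C, and turning that group into boron costs two or three extra steps. A copper-catalysed coupling of a bromo-chloroarene puts the ether where bromine was and keeps chlorine as the later boron site. The forward reaction must tolerate an ortho benzyloxy group and leave C–Cl alone.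

**10 to 9.** The benzyl–oxygen bond is cut; 2-bromo-5-chlorophenol (9) carries all three ring C substituents in the right positions.

**8 to 7 to 5 and 2 (D–A bridge).** The bibenzyl CH2–CH2 bond is traced to the stilbene 7 and cut at the double bond to aldehyde 5 and phosphonium salt 2, which reacts through ylide 6. Hydrogenation of 7 also removes the ring D benzyl ether, so phenol 8 appears without a separate deprotection. The ring A and ring D oxygens are never free at the same time.

**5 to 3 and 4; 2 to 1.** The A–O–B ether is cut at the ring B carbon, giving isovanillin (3), which supplies the methoxy group, and methyl 4-fluorobenzoate (4). The ester is chosen over the corresponding aldehyde so that only the ring A aldehyde reacts in the Wittig step. Salt 2 comes in one step from 3-(benzyloxy)benzyl alcohol (1).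

## Roads not taken

**Alternative 1:** The cut is the ring A carbon–oxygen bond of the A–O–B ether. The open-chain bis(2,6-dihalophenol) A1 (ring A a 2,6-dibromophenol, ring B a 2,6-dichlorophenol, ring C oxygen as pivalate) would be oxidised with Tl(NO3)3. The ring B phenol oxygen adds to a bromine-bearing ortho carbon of ring A, and zinc reduction of the dienone gives the macrocyclic diaryl ether A2.
- Merits: the closure is biomimetic, needs no activating group on carbon, and leaves both ethano bridges at their final oxidation level. Oxidative phenol coupling of this kind has better precedent for closing diaryl ether macrocycles than a carbonylative three-component closure has for rings of this size.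
- Weak points: Tl(NO3)3 is stoichiometric and toxic. Four halogens must be installed only to steer the oxidation, and three remain in A2. Ring A emerges as a free phenol, so the methyl ether must be made after ring closure, which forces the pivalate on ring C. At least three operations follow A2 (O-methylation, removal of one bromine and two chlorines, pivalate cleavage), against one after 16. The halogen pattern biases but does not guarantee which phenol is oxidised.
- Comparison: the chosen plan sets a catalytic ring closure, oxygen substituents that are correct from the purchased arenes, and a one-step endgame against the better macrocyclisation precedent of this road.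

**Alternative 2:** The cut is the CH2–CH2 bond of the D–A bridge, reached through a ring one atom larger. The 21-membered dibenzyl ether A3 would be lithiated at a benzylic carbon with n-butyllithium, and a [1,2]-shift of the other benzyl group from oxygen to carbon would give the 20-membered racemic 1,2-diarylethanol A4. The hydroxyl is then removed by hydrogenolysis.
- Merits: closing A3 by benzyl ether formation is more secure than the palladium-catalysed closure chosen here. The C–C bond then forms inside an existing ring, so no dilution problem arises at that stage. The site of lithiation does not matter, since both carbinols give the same bibenzyl.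
- Weak points: the [1,2]-Wittig shift runs through a radical pair and is rarely clean. In A3 n-butyllithium can also metalate ortho to the methoxy group and to the diaryl ether oxygens, and the free ring C phenol consumes base. The carbinol still has to be deoxygenated, so the endgame is no shorter.
- Comparison: this road has the safer ring closure and the less certain C–C bond formation. The chosen plan forms the C–C bonds under near-neutral catalytic conditions that the diaryl ethers tolerate, at a similar step count.

**Alternative 3:** The cut is the ring C carbon–oxygen bond of the C–O–D ether, with ring C carried as a non-aromatic 2,3-epoxycyclohexanone. With Cs2CO3 at high dilution the ring D phenoxide of A5 would open the epoxide at C2, and loss of water would give the macrocyclic 2-aryloxycyclohex-2-enone A6 (racemic). Dehydrogenation then makes ring C aromatic.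
- Merits: the closure is metal-free and uses a reactive sp3 electrophile. The seco chain is more flexible than one with a para-phenylene. The ring C hydroxyl arises from the ketone, so ring C needs no protecting group; in that respect this road is better than the chosen one.
- Weak points: A5 cannot be bought as an arene. Its 5-substituted epoxycyclohexanone must be built over several steps, with stereocentres that are later destroyed. The phenoxide may open the epoxide at C3, or the epoxy ketone may enolise under base. The final aromatisation is an oxidation in the presence of three electron-rich arenes and four benzylic CH2 groups.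
- Comparison: the chosen plan pays with one benzyl group, removed at no cost in the last step, and in return uses only aromatic building blocks with the substitution already in place.

Key step: step 10

## Route

Step 1
Reactants: 1 3-(benzyloxy)benzyl alcohol
Product: 2 [3-(benzyloxy)benzyl]triphenylphosphonium bromide
Conditions: PPh3·HBr, MeCN, reflux
Reagents that add atoms: triphenylphosphine hydrobromide, [Br-].c1ccc(cc1)[PH+](c1ccccc1)c1ccccc1
Why: Direct conversion of a benzylic alcohol into its benzyltriphenylphosphonium bromide with PPh3·HBr (acid-promoted substitution at the benzylic carbon) is a standard entry to Wittig salts; the buffered acidity should leave the aryl benzyl ether intact.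

Step 2
Reactants: 3 isovanillin (3-hydroxy-4-methoxybenzaldehyde); 4 methyl 4-fluorobenzoate
Product: 5 methyl 4-(5-formyl-2-methoxyphenoxy)benzoate
Conditions: Cs2CO3, DMSO, 110 °C
Reagents that add atoms: none
Why: Nucleophilic aromatic substitution: the para ester stabilises the Meisenheimer intermediate and fluoride leaves. The ester keeps the ring B carbon at a different oxidation level from the ring A aldehyde, so only the latter reacts in step 3.

Step 3
Reactants: 5 methyl 4-(5-formyl-2-methoxyphenoxy)benzoate; 2 [3-(benzyloxy)benzyl]triphenylphosphonium bromide
Product: 7 methyl 4-[5-[2-[3-(benzyloxy)phenyl]ethenyl]-2-methoxyphenoxy]benzoate (E/Z mixture), via phosphorus ylide 6 (not isolated)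
Conditions: K2CO3, 18-crown-6 (cat.), CH2Cl2, reflux
Reagents that add atoms: none
Why: Wittig olefination of an aromatic aldehyde with a semi-stabilised benzylic ylide under solid–liquid phase-transfer conditions that are mild enough for the methyl ester; the alkene geometry is irrelevant because it is saturated next.

Step 4
Reactants: 7 methyl 4-[5-[2-[3-(benzyloxy)phenyl]ethenyl]-2-methoxyphenoxy]benzoate (E/Z mixture)
Product: 8 methyl 4-[5-[2-(3-hydroxyphenyl)ethyl]-2-methoxyphenoxy]benzoate
Conditions: H2 (1 atm), 10% Pd/C, EtOAc/MeOH, rt
Reagents that add atoms: none
Why: Catalytic hydrogenation saturates the stilbene and hydrogenolyses the ring D benzyl ether in the same operation, so the phenol for the second diaryl ether appears without a separate deprotection; ester and diaryl ether are inert.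

Step 5
Reactants: 9 2-bromo-5-chlorophenol
Product: 10 2-(benzyloxy)-1-bromo-4-chlorobenzene
Conditions: BnBr, K2CO3, acetone, reflux
Reagents that add atoms: benzyl bromide, BrCc1ccccc1
Why: Williamson etherification of a phenol; benzyl is chosen for ring C because it should survive every later step and leave in the final hydrogenolysis.

Step 6
Reactants: 8 methyl 4-[5-[2-(3-hydroxyphenyl)ethyl]-2-methoxyphenoxy]benzoate; 10 2-(benzyloxy)-1-bromo-4-chlorobenzene
Product: 11 methyl 4-[5-[2-[3-[2-(benzyloxy)-4-chlorophenoxy]phenyl]ethyl]-2-methoxyphenoxy]benzoate
Conditions: CuI (10 mol%), N,N-dimethylglycine hydrochloride (30 mol%), Cs2CO3, dioxane, 100 °C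
Reagents that add atoms: none
Why: Ligand-accelerated Ullmann diaryl ether synthesis: monovalent copper activates the C–Br bond and leaves the C–Cl bond untouched, so the chloride para to the new ether is kept as the site for boron. Ortho-alkoxy aryl bromides are established partners in copper-mediated diaryl ether formation.

Step 7
Reactants: 11 methyl 4-[5-[2-[3-[2-(benzyloxy)-4-chlorophenoxy]phenyl]ethyl]-2-methoxyphenoxy]benzoate
Product: 12 [4-[5-[2-[3-[2-(benzyloxy)-4-chlorophenoxy]phenyl]ethyl]-2-methoxyphenoxy]phenyl]methanol
Conditions: i-Bu2AlH, CH2Cl2, −78 to 0 °C; aq. potassium sodium tartrate (KNaC4H4O6)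
Reagents that add atoms: none
Why: Hydride reduction of the benzoate ester to the benzylic alcohol; aryl chloride, benzyl ether and diaryl ethers are inert to i-Bu2AlH.

Step 8
Reactants: 12 [4-[5-[2-[3-[2-(benzyloxy)-4-chlorophenoxy]phenyl]ethyl]-2-methoxyphenoxy]phenyl]methanol
Product: 13 [4-[5-[2-[3-[2-(benzyloxy)-4-(4,4,5,5-tetramethyl-1,3,2-dioxaborolan-2-yl)phenoxy]phenyl]ethyl]-2-methoxyphenoxy]phenyl]methanol
Conditions: B2pin2, Pd2(dba)3 (2 mol%), XPhos (8 mol%), KOAc, dioxane, 110 °C
Reagents that add atoms: bis(pinacolato)diboron, CC1(C)OB(OC1(C)C)B1OC(C)(C)C(C)(C)O1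
Why: Miyaura borylation of an electron-rich aryl chloride, for which the dialkylbiarylphosphine XPhos enables oxidative addition into C–Cl; KOAc is too weak a base to promote Suzuki coupling of the product, and the free benzylic alcohol is tolerated.

Step 9
Reactants: 13 [4-[5-[2-[3-[2-(benzyloxy)-4-(4,4,5,5-tetramethyl-1,3,2-dioxaborolan-2-yl)phenoxy]phenyl]ethyl]-2-methoxyphenoxy]phenyl]methanol
Product: 14 2-[3-(benzyloxy)-4-[3-[2-[3-[4-(bromomethyl)phenoxy]-4-methoxyphenyl]ethyl]phenoxy]phenyl]-4,4,5,5-tetramethyl-1,3,2-dioxaborolane
Conditions: CBr4, PPh3, CH2Cl2, 0 °C
Reagents that add atoms: carbon tetrabromide, BrC(Br)(Br)Br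
Why: Appel bromination converts the primary benzylic alcohol to the bromide under neutral conditions that do not touch the pinacol boronate or the benzyl ether; the halide is made last because it would not survive the borylation.

Step 10
Reactants: 14 2-[3-(benzyloxy)-4-[3-[2-[3-[4-(bromomethyl)phenoxy]-4-methoxyphenyl]ethyl]phenoxy]phenyl]-4,4,5,5-tetramethyl-1,3,2-dioxaborolane; 15 carbon monoxide
Product: 16 macrocyclic 1,2-diarylethanone (pakyonol skeleton with C=O at the bridge carbon on ring C and the ring C oxygen as benzyl ether)
Conditions: CO (5 bar), Pd(OAc)2 (10 mol%), PCy3·HBF4 (20 mol%), K3PO4 (3 equiv), toluene/H2O 20:1, 80 °C; 14 fed by pump over 12 h (final 2 mM)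
Reagents that add atoms: none
Why: Zerovalent palladium, formed in situ from Pd(OAc)2 and PCy3, adds oxidatively to the benzylic C–Br bond of 14, and CO (15) inserts into the benzyl–palladium bond, which has no β-hydrogen, to give an arylacetyl palladium bromide. Base-assisted transfer of the ring C aryl group from the pinacol boronate then gives an acyl(aryl)palladium species as a 21-membered palladacycle, and reductive elimination at the acyl–aryl bond contracts it to the 20-membered ring of 16. The closest known reaction is the carbonylative Suzuki–Miyaura coupling of benzyl halides with arylboron reagents to 1,2-diarylethanones under Pd(OAc)2, PCy3 and K3PO4, and carbonylative cross-couplings have been used to close macrocyclic ketones. The ring is closed end to end at the C(=O)–aryl bond under pseudo-high dilution, which should hold back chain-to-chain coupling and dibenzyl ketone formation. No stereocentre is formed. The selectivity needed is CO insertion before aryl transfer, because direct benzyl–aryl coupling would give the 19-membered diarylmethane; CO pressure and the slow transmetalation of a pinacol boronate secure this, while a limited amount of water activates boron without diverting the acyl palladium to the arylacetic acid. Because the new bridge is an sp3 CH2 next to a carbonyl, the closing chain has no enforced planar or linear unit.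

Step 11
Reactants: 16 macrocyclic 1,2-diarylethanone (ring C oxygen benzylated)
Product: 19 pakyonol, via phenolic macrocyclic ketone 17 (not isolated), via macrocyclic benzylic carbinol 18 (not isolated)
Conditions: H2 (4 bar), 10% Pd/C, HClO4 (cat.), AcOH/EtOAc, rt
Reagents that add atoms: none
Why: Hydrogenolysis over Pd/C removes the benzyl ether and reduces the aryl ketone to the benzylic carbinol, whose C–O bond is then cleaved under acid catalysis because the para aryloxy group on ring C stabilises benzylic cation character. Reduction of aryl ketones to methylene over Pd/C with a strong-acid promoter is a standard transformation, and the carbinol stereocentre is transient.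

## Compound list

1 | 3-(benzyloxy)benzyl alcohol | OCc1cccc(OCc2ccccc2)c1 | starting material
2 | [3-(benzyloxy)benzyl]triphenylphosphonium bromide | [Br-].c1ccc(COc2cccc(C[P+](c3ccccc3)(c3ccccc3)c3ccccc3)c2)cc1 | intermediate
3 | isovanillin (3-hydroxy-4-methoxybenzaldehyde) | COc1ccc(C=O)cc1O | starting material
4 | methyl 4-fluorobenzoate | COC(=O)c1ccc(F)cc1 | starting material
5 | methyl 4-(5-formyl-2-methoxyphenoxy)benzoate | COC(=O)c1ccc(Oc2cc(C=O)ccc2OC)cc1 | intermediate
6 | [3-(benzyloxy)benzylidene]triphenylphosphorane (ylide, not isolated) | c1ccc(COc2cccc(C=P(c3ccccc3)(c3ccccc3)c3ccccc3)c2)cc1 | intermediate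
7 | methyl 4-[5-[2-[3-(benzyloxy)phenyl]ethenyl]-2-methoxyphenoxy]benzoate (E/Z mixture) | COC(=O)c1ccc(Oc2cc(C=Cc3cccc(OCc4ccccc4)c3)ccc2OC)cc1 | intermediate
8 | methyl 4-[5-[2-(3-hydroxyphenyl)ethyl]-2-methoxyphenoxy]benzoate | COC(=O)c1ccc(Oc2cc(CCc3cccc(O)c3)ccc2OC)cc1 | intermediate
9 | 2-bromo-5-chlorophenol | Oc1cc(Cl)ccc1Br | starting material
10 | 2-(benzyloxy)-1-bromo-4-chlorobenzene | Clc1ccc(Br)c(OCc2ccccc2)c1 | intermediate
11 | methyl 4-[5-[2-[3-[2-(benzyloxy)-4-chlorophenoxy]phenyl]ethyl]-2-methoxyphenoxy]benzoate | COC(=O)c1ccc(Oc2cc(CCc3cccc(Oc4ccc(Cl)cc4OCc4ccccc4)c3)ccc2OC)cc1 | intermediate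
12 | [4-[5-[2-[3-[2-(benzyloxy)-4-chlorophenoxy]phenyl]ethyl]-2-methoxyphenoxy]phenyl]methanol | OCc1ccc(Oc2cc(CCc3cccc(Oc4ccc(Cl)cc4OCc4ccccc4)c3)ccc2OC)cc1 | intermediate
13 | [4-[5-[2-[3-[2-(benzyloxy)-4-(4,4,5,5-tetramethyl-1,3,2-dioxaborolan-2-yl)phenoxy]phenyl]ethyl]-2-methoxyphenoxy]phenyl]methanol | OCc1ccc(Oc2cc(CCc3cccc(Oc4ccc(B5OC(C)(C)C(C)(C)O5)cc4OCc4ccccc4)c3)ccc2OC)cc1 | intermediate
14 | 2-[3-(benzyloxy)-4-[3-[2-[3-[4-(bromomethyl)phenoxy]-4-methoxyphenyl]ethyl]phenoxy]phenyl]-4,4,5,5-tetramethyl-1,3,2-dioxaborolane (seco benzyl bromide and arylboronate) | COc1ccc(CCc2cccc(Oc3ccc(B4OC(C)(C)C(C)(C)O4)cc3OCc3ccccc3)c2)cc1Oc1ccc(CBr)cc1 | intermediate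
15 | carbon monoxide | [C-]#[O+] | starting material
16 | macrocyclic 1,2-diarylethanone: pakyonol skeleton with C=O at the bridge carbon on ring C and the ring C oxygen as benzyl ether | COc1ccc2cc1Oc1ccc(cc1)CC(=O)c1ccc(c(OCc3ccccc3)c1)Oc1cccc(c1)CC2 | intermediate
17 | phenolic macrocyclic ketone (16 without the benzyl group, not isolated) | COc1ccc2cc1Oc1ccc(cc1)CC(=O)c1ccc(c(O)c1)Oc1cccc(c1)CC2 | intermediate
18 | macrocyclic benzylic carbinol (racemic, hydroxyl on the bridge carbon at ring C, not isolated) | COc1ccc2cc1Oc1ccc(cc1)CC(O)c1ccc(c(O)c1)Oc1cccc(c1)CC2 | intermediate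
19 | pakyonol | COc1ccc2cc1Oc1ccc(cc1)CCc1ccc(c(O)c1)Oc1cccc(c1)CC2 | target

## Step count and least certain steps

Total: 11 steps. Longest linear sequence: 9 steps (steps 2, 3, 4, 6, 7, 8, 9, 10 and 11, from isovanillin).

**Step 10 (key step).** The most likely failures are chain-to-chain coupling outrunning ring closure, aryl transfer before CO insertion (ring-contracted diarylmethane), capture of the acyl palladium by water, and loss of the benzylic bromide by hydrolysis or by quaternisation of free PCy3. Slow feed, CO pressure and limited water address these from within. The fallback closes the B–C bridge by the classical intramolecular Wittig olefination of bis(bibenzyl) synthesis. It sets out from 8 and comes back at 19.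
- LiAlH4 reduces 8 to 3-[2-[3-[4-(hydroxymethyl)phenoxy]-4-methoxyphenyl]ethyl]phenol F1.
- 4-Fluoro-3-hydroxybenzaldehyde is benzylated (BnBr, K2CO3) to 3-(benzyloxy)-4-fluorobenzaldehyde F2.
- Nucleophilic aromatic substitution of F2 by the phenoxide of F1 (K2CO3, DMF, 100 °C) should give the aldehyde alcohol F3.
- PBr3 converts F3 into the benzylic bromide F4, and PPh3 in toluene gives the formyl phosphonium bromide F5.
- NaOMe under high dilution should close the macrocyclic stilbene F6 (E/Z mixture).
- Hydrogenation over Pd/C saturates the alkene and removes the benzyl ether, giving 19.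

**Step 6.** Copper insertion and C–O coupling next to the ortho benzyloxy group may be slow, leading to incomplete conversion or reductive loss of bromine. The fallback replaces the copper coupling by nucleophilic aromatic substitution on a nitro-activated fluoride and the chloride by an iodide. It sets out from 8 and comes back at 13.
- 2-Fluoro-5-nitrophenol is benzylated to 2-(benzyloxy)-1-fluoro-4-nitrobenzene F7.
- Substitution by 8 (K2CO3, DMF, 80 °C) should give the nitro diaryl ether F8.
- Fe powder and NH4Cl reduce it to the aniline F9.
- Diazotisation and iodination (NaNO2, p-TsOH, KI, MeCN/H2O) give the aryl iodide F10.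
- i-Bu2AlH gives the iodo benzylic alcohol F11.
- Miyaura borylation (PdCl2(dppf), B2pin2, KOAc, dioxane, 80 °C) gives 13.

**Step 11.** The one-pot reduction may stall at the carbinol stage if C–O hydrogenolysis is slow, or the acid may promote side reactions of the phenol. The fallback separates the two tasks. It sets out from 16 and comes back at 19: ionic hydrogenation with Et3SiH in CF3CO2H/CH2Cl2 should reduce the aryl ketone to methylene and give O-benzylpakyonol F12, and neutral hydrogenolysis (H2, Pd/C, EtOAc) then removes the benzyl ether.

**Step 2.** Substitution at a fluoride activated only by an ester may be slow, with incomplete conversion and thermal degradation of the aldehyde on prolonged heating. The fallback is a copper-catalysed Ullmann coupling of 3 with methyl 4-bromobenzoate (CuI, N,N-dimethylglycine hydrochloride, Cs2CO3, dioxane, 90 °C). It sets out from 3 and comes back at 5 without any new intermediate.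

## Further compounds

F1 | step 10 | 3-[2-[3-[4-(hydroxymethyl)phenoxy]-4-methoxyphenyl]ethyl]phenol | OCc1ccc(Oc2cc(CCc3cccc(O)c3)ccc2OC)cc1
F2 | step 10 | 3-(benzyloxy)-4-fluorobenzaldehyde | O=Cc1ccc(F)c(OCc2ccccc2)c1
F3 | step 10 | 3-(benzyloxy)-4-[3-[2-[3-[4-(hydroxymethyl)phenoxy]-4-methoxyphenyl]ethyl]phenoxy]benzaldehyde | OCc1ccc(Oc2cc(CCc3cccc(Oc4ccc(C=O)cc4OCc4ccccc4)c3)ccc2OC)cc1
F4 | step 10 | 3-(benzyloxy)-4-[3-[2-[3-[4-(bromomethyl)phenoxy]-4-methoxyphenyl]ethyl]phenoxy]benzaldehyde | BrCc1ccc(Oc2cc(CCc3cccc(Oc4ccc(C=O)cc4OCc4ccccc4)c3)ccc2OC)cc1
F5 | step 10 | [4-[5-[2-[3-[2-(benzyloxy)-4-formylphenoxy]phenyl]ethyl]-2-methoxyphenoxy]benzyl]triphenylphosphonium bromide | [Br-].O=Cc1ccc(Oc2cccc(CCc3ccc(OC)c(Oc4ccc(C[P+](c5ccccc5)(c5ccccc5)c5ccccc5)cc4)c3)c2)c(OCc2ccccc2)c1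
F6 | step 10 | macrocyclic stilbene (E/Z mixture; C=C in the B–C bridge, ring C oxygen benzylated) | COc1ccc2cc1Oc1ccc(cc1)C=Cc1ccc(c(OCc3ccccc3)c1)Oc1cccc(c1)CC2
F7 | step 6 | 2-(benzyloxy)-1-fluoro-4-nitrobenzene | O=[N+]([O-])c1ccc(F)c(OCc2ccccc2)c1
F8 | step 6 | methyl 4-[5-[2-[3-[2-(benzyloxy)-4-nitrophenoxy]phenyl]ethyl]-2-methoxyphenoxy]benzoate | COC(=O)c1ccc(Oc2cc(CCc3cccc(Oc4ccc([N+](=O)[O-])cc4OCc4ccccc4)c3)ccc2OC)cc1
F9 | step 6 | methyl 4-[5-[2-[3-[4-amino-2-(benzyloxy)phenoxy]phenyl]ethyl]-2-methoxyphenoxy]benzoate | COC(=O)c1ccc(Oc2cc(CCc3cccc(Oc4ccc(N)cc4OCc4ccccc4)c3)ccc2OC)cc1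
F10 | step 6 | methyl 4-[5-[2-[3-[2-(benzyloxy)-4-iodophenoxy]phenyl]ethyl]-2-methoxyphenoxy]benzoate | COC(=O)c1ccc(Oc2cc(CCc3cccc(Oc4ccc(I)cc4OCc4ccccc4)c3)ccc2OC)cc1
F11 | step 6 | [4-[5-[2-[3-[2-(benzyloxy)-4-iodophenoxy]phenyl]ethyl]-2-methoxyphenoxy]phenyl]methanol | OCc1ccc(Oc2cc(CCc3cccc(Oc4ccc(I)cc4OCc4ccccc4)c3)ccc2OC)cc1
F12 | step 11 | O-benzylpakyonol (ring C oxygen as benzyl ether) | COc1ccc2cc1Oc1ccc(cc1)CCc1ccc(c(OCc3ccccc3)c1)Oc1cccc(c1)CC2
F0 | step 2 | none | none
A1 | alternative 1 | open-chain bis(2,6-dihalophenol) with ring C pivalate | Oc1c(Br)cc(CCc2cccc(Oc3ccc(CCc4cc(Cl)c(O)c(Cl)c4)cc3OC(=O)C(C)(C)C)c2)cc1Br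
A2 | alternative 1 | macrocyclic diaryl ether with free ring A phenol, one bromine and two chlorines | Oc1c(Br)cc2cc1Oc1c(Cl)cc(cc1Cl)CCc1ccc(c(OC(=O)C(C)(C)C)c1)Oc1cccc(c1)CC2
A3 | alternative 2 | 21-membered macrocyclic dibenzyl ether | COc1ccc2cc1Oc1ccc(cc1)CCc1ccc(c(O)c1)Oc1cccc(c1)COC2
A4 | alternative 2 | macrocyclic 1,2-diarylethanol (racemic) | COc1ccc2cc1Oc1ccc(cc1)CCc1ccc(c(O)c1)Oc1cccc(c1)C(O)C2
A5 | alternative 3 | seco ring D phenol with tethered 5-substituted 2,3-epoxycyclohexanone (diastereomer mixture) | COc1ccc(CCc2cccc(O)c2)cc1Oc1ccc(CCC2CC(=O)C3OC3C2)cc1
A6 | alternative 3 | macrocyclic 2-aryloxycyclohex-2-enone (racemic) | COc1ccc2cc1Oc1ccc(cc1)CCC1CC(=O)C(=CC1)Oc1cccc(c1)CC2
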